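**Plan**

- The target is read as (2S,4R), the 2,4-trans flavan-4-ol. Retrosynthetic cuts, in order: the 5-O–Si bond and the C4–O bond (OH from a helper OMe); then O1–C2 and C3–C4 together (retro oxa-[4+2]); then the C8–prenyl bond (retro-Claisen) and the ether O–C bonds on the A ring.
- Enabling feature: C4 is ortho to O1 on the phloroglucinol A ring, so O1–C8a=C4a–C4 is a latent 1-oxadiene (an ortho-quinone methide at the aldehyde oxidation level). C2 carries a 4-hydroxyphenyl group, so C2–C3 is the alkene of 4-vinylphenol.
- Forward: phloroglucinaldehyde is methylated at O-4, mono-etherified, silylated and taken through Lindlar reduction and Claisen rearrangement, so that the prenyl group sits next to the only free OH. 4-Vinylphenol comes from 4-acetoxystyrene.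
- The pyran ring is closed last, by a chiral-acid cycloaddition of the alkoxy ortho-quinone methide with 4-vinylphenol. The helper 4-OMe is then exchanged for OH and the silyl group removed.
- Stereochemistry: C2 (S) from the chiral phosphoric acid in the cycloaddition; C4 (R) from axial capture of the flavan-4-yl cation by water, trans to the C2 aryl group.

Key step: step 7

Assumption: the sense of induction of the phosphoric acid cannot be predicted for this substrate pair; the TRIP antipode that furnishes the 2S series is the one to be used.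

**Route**

Step 1
Reactants: 1 2,4,6-trihydroxybenzaldehyde
Product: 2 2,6-dihydroxy-4-methoxybenzaldehyde
Conditions: Me2SO4 (1.0 equiv), K2CO3 (1.0 equiv), acetone, 0 °C to rt
Reagents that add atoms: dimethyl sulfate COS(=O)(=O)OC
Why: Williamson O-methylation: the 4-OH, para to the formyl group and not hydrogen-bonded to it, is the most acidic and should react first, while the hard sulfate electrophile favours O- over C-methylation.

Step 2
Reactants: 2 2,6-dihydroxy-4-methoxybenzaldehyde; 3 3-chloro-3-methylbut-1-yne
Product: 4 2-hydroxy-4-methoxy-6-[(2-methylbut-3-yn-2-yl)oxy]benzaldehyde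
Conditions: K2CO3, KI (cat.), CuI (cat.), DMF, 60 °C
Reagents that add atoms: none
Why: Copper-assisted propargylic O-alkylation (Williamson type, through the copper acetylide/allenylidene of 3): the two OH groups of 2 are equivalent, and after the first etherification the remaining OH is chelated to the formyl group and should resist a second alkylation.

Step 3
Reactants: 4 2-hydroxy-4-methoxy-6-[(2-methylbut-3-yn-2-yl)oxy]benzaldehyde
Product: 5 2-(tert-butyldimethylsilyloxy)-4-methoxy-6-[(2-methylbut-3-yn-2-yl)oxy]benzaldehyde
Conditions: TBSCl, imidazole, DMF, rt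
Reagents that add atoms: tert-butyldimethylsilyl chloride CC(C)(C)[Si](C)(C)Cl
Why: Silylation of the one remaining phenol (silyl ether formation), which masks the future 5-OH so that only the oxygen freed in step 5 can later become O1.

Step 4
Reactants: 5 2-(tert-butyldimethylsilyloxy)-4-methoxy-6-[(2-methylbut-3-yn-2-yl)oxy]benzaldehyde
Product: 6 2-(tert-butyldimethylsilyloxy)-4-methoxy-6-[(2-methylbut-3-en-2-yl)oxy]benzaldehyde
Conditions: H2 (1 atm), Lindlar catalyst, quinoline, EtOAc, rt
Reagents that add atoms: none
Why: Lindlar semihydrogenation of the terminal alkyne to the 1,1-dimethylallyl ether; aldehyde and aryl silyl ether are inert to the poisoned catalyst.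

Step 5
Reactants: 6 2-(tert-butyldimethylsilyloxy)-4-methoxy-6-[(2-methylbut-3-en-2-yl)oxy]benzaldehyde
Product: 8 6-(tert-butyldimethylsilyloxy)-2-hydroxy-4-methoxy-3-(3-methylbut-2-en-1-yl)benzaldehyde, via ortho-dienone 7 (not isolated)
Conditions: PhMe, 110 °C
Reagents that add atoms: none
Why: Aromatic Claisen rearrangement: the [3,3] shift to the only hydrogen-bearing ortho carbon inverts the allyl unit to a prenyl group and dienone 7 tautomerises to the phenol, so the prenyl group ends next to the free OH that will become O1.

Step 6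
Reactants: 9 4-acetoxystyrene
Product: 10 4-vinylphenol
Conditions: K2CO3 (5 mol %), MeOH, 0 °C; neutral work-up, used at once as a cold CH2Cl2 solution
Reagents that add atoms: none
Why: Base-catalysed transesterification (methanolysis) of the aryl acetate; 10 is prone to polymerise and is therefore made fresh and not stored.

Step 7
Reactants: 8 6-(tert-butyldimethylsilyloxy)-2-hydroxy-4-methoxy-3-(3-methylbut-2-en-1-yl)benzaldehyde; 10 4-vinylphenol
Product: 13 4-[(2S,4R)-5-(tert-butyldimethylsilyloxy)-4,7-dimethoxy-8-(3-methylbut-2-en-1-yl)-3,4-dihydro-2H-chromen-2-yl]phenol, via dimethyl acetal 11 (not isolated), via ortho-quinone methide 12 (not isolated)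
Conditions: HC(OMe)3 (1.5 equiv), TRIP (10 mol %; whichever enantiomer gives 13), 5 Å MS, CH2Cl2, −30 °C; then 10 (1.5 equiv, slow addition), −30 to 0 °C
Reagents that add atoms: trimethyl orthoformate COC(OC)OC
Why: Proposed new method: the acid turns 8 and the orthoformate into acetal 11, which loses methanol to the 1-methoxy ortho-quinone methide 12 (oxadiene O1=C8a–C4a=C4); the vinyl terminus of 10 adds to C4, and the para-hydroxybenzylic cation so formed, a protonated para-quinone methide, is captured at C2 by O1. The closest known reaction types are the Lewis-acid three-component coupling of salicylaldehydes, trimethyl orthoformate and styrenes to 4-methoxy-2-arylchromans and the chiral-phosphoric-acid [4+2] cycloadditions of ortho-quinone methides with vinylphenols; new is the enantioselective use of an alkoxy-substituted ortho-quinone methide with 4-vinylphenol. The pyran ring closes by an inverse-electron-demand oxa-[4+2] cycloaddition that forms C3–C4 and O1–C2, asynchronous or stepwise, in the stepwise limit a 6-exo-trig addition of O1 to the quinone methide carbon. C4 is set by the phosphate, which is expected to bridge the carbonyl oxygen of 12 and the 4'-OH of 10 and so to select one face of 12; C2 is set relative to C4 in a chair-like closure with the aryl group equatorial and the 4-methoxy group pseudo-axial, away from the peri 5-silyloxy group, which gives the 2,4-trans ether, and the catalyst antipode is chosen for 2S. Regioselectivity follows from polarity (nucleophilic CH2 terminus to C4, aryl-stabilised carbon to O1) and from the single free OH, which lies next to the prenyl group and so puts that group at C8; the weak acid and low temperature should spare the prenyl alkene and keep 10 from oligomerising. Only C2 has to survive, since step 8 re-sets C4, but 13 is freed of any 2,4-cis epimer first, because an epimer made from the same face of 12 would be 2R.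

Step 8
Reactants: 13 4-[(2S,4R)-5-(tert-butyldimethylsilyloxy)-4,7-dimethoxy-8-(3-methylbut-2-en-1-yl)-3,4-dihydro-2H-chromen-2-yl]phenol
Product: 14 (2S,4R)-5-(tert-butyldimethylsilyloxy)-2-(4-hydroxyphenyl)-7-methoxy-8-(3-methylbut-2-en-1-yl)-3,4-dihydro-2H-chromen-4-ol
Conditions: 0.05 M HCl, THF/H2O (4:1), 0 °C; NaHCO3 quench
Reagents that add atoms: water O
Why: SN1 hydrolysis through the flavan-4-yl cation (stabilised by O1, the 5-silyloxy and the 7-methoxy group), which water should capture on the axial trajectory opposite the equatorial C2 aryl group to give the pseudo-axial 4R alcohol, the 2,4-trans isomer that is also favoured at equilibrium because it avoids the peri contact with the 5-silyloxy group; C2 is not touched.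

Step 9
Reactants: 14 (2S,4R)-5-(tert-butyldimethylsilyloxy)-2-(4-hydroxyphenyl)-7-methoxy-8-(3-methylbut-2-en-1-yl)-3,4-dihydro-2H-chromen-4-ol
Product: 15 (2S,4R)-2-(4-hydroxyphenyl)-7-methoxy-8-(3-methylbut-2-en-1-yl)-3,4-dihydro-2H-chromene-4,5-diol (4,5,4'-trihydroxy-7-methoxy-8-prenylflavan)
Conditions: TBAF (1.1 equiv), AcOH (1.1 equiv), THF, 0 °C
Reagents that add atoms: none
Why: Fluoride-induced cleavage of the aryl silyl ether (desilylation); acetic acid buffers the phenoxide so that neither quinone methide formation nor loss of the C4 hydroxyl should be triggered, and no stereocentre is involved.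

**Compound list**

1 | 2,4,6-trihydroxybenzaldehyde | O=Cc1c(O)cc(O)cc1O | starting material
2 | 2,6-dihydroxy-4-methoxybenzaldehyde | COc1cc(O)c(C=O)c(O)c1 | intermediate
3 | 3-chloro-3-methylbut-1-yne | CC(C)(Cl)C#C | starting material
4 | 2-hydroxy-4-methoxy-6-[(2-methylbut-3-yn-2-yl)oxy]benzaldehyde | COc1cc(O)c(C=O)c(OC(C)(C)C#C)c1 | intermediate
5 | 2-(tert-butyldimethylsilyloxy)-4-methoxy-6-[(2-methylbut-3-yn-2-yl)oxy]benzaldehyde | COc1cc(O[Si](C)(C)C(C)(C)C)c(C=O)c(OC(C)(C)C#C)c1 | intermediate
6 | 2-(tert-butyldimethylsilyloxy)-4-methoxy-6-[(2-methylbut-3-en-2-yl)oxy]benzaldehyde | COc1cc(O[Si](C)(C)C(C)(C)C)c(C=O)c(OC(C)(C)C=C)c1 | intermediate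
7 | 2-(tert-butyldimethylsilyloxy)-4-methoxy-5-(3-methylbut-2-en-1-yl)-6-oxocyclohexa-1,3-diene-1-carbaldehyde (ortho-dienone; transient C5 centre unassigned, lost on tautomerisation) | O=CC1=C(O[Si](C)(C)C(C)(C)C)C=C(OC)C(CC=C(C)C)C1=O | intermediate (not isolated)
8 | 6-(tert-butyldimethylsilyloxy)-2-hydroxy-4-methoxy-3-(3-methylbut-2-en-1-yl)benzaldehyde | COc1cc(O[Si](C)(C)C(C)(C)C)c(C=O)c(O)c1CC=C(C)C | intermediate
9 | 4-acetoxystyrene (4-ethenylphenyl acetate) | CC(=O)Oc1ccc(C=C)cc1 | starting material
10 | 4-vinylphenol | C=Cc1ccc(O)cc1 | intermediate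
11 | 3-(tert-butyldimethylsilyloxy)-2-(dimethoxymethyl)-5-methoxy-6-(3-methylbut-2-en-1-yl)phenol (dimethyl acetal of 8) | COc1cc(O[Si](C)(C)C(C)(C)C)c(C(OC)OC)c(O)c1CC=C(C)C | intermediate (not isolated)
12 | 5-(tert-butyldimethylsilyloxy)-3-methoxy-6-(methoxymethylidene)-2-(3-methylbut-2-en-1-yl)cyclohexa-2,4-dien-1-one (ortho-quinone methide; geometry of the exocyclic C=C left open) | O=C1C(CC=C(C)C)=C(OC)C=C(O[Si](C)(C)C(C)(C)C)C1=COC | intermediate (not isolated)
13 | 4-[(2S,4R)-5-(tert-butyldimethylsilyloxy)-4,7-dimethoxy-8-(3-methylbut-2-en-1-yl)-3,4-dihydro-2H-chromen-2-yl]phenol (2,4-trans) | COc1cc(O[Si](C)(C)C(C)(C)C)c2c(c1CC=C(C)C)O[C@H](c1ccc(O)cc1)C[C@H]2OC | intermediate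
14 | (2S,4R)-5-(tert-butyldimethylsilyloxy)-2-(4-hydroxyphenyl)-7-methoxy-8-(3-methylbut-2-en-1-yl)-3,4-dihydro-2H-chromen-4-ol (2,4-trans) | COc1cc(O[Si](C)(C)C(C)(C)C)c2c(c1CC=C(C)C)O[C@H](c1ccc(O)cc1)C[C@H]2O | intermediate
15 | (2S,4R)-2-(4-hydroxyphenyl)-7-methoxy-8-(3-methylbut-2-en-1-yl)-3,4-dihydro-2H-chromene-4,5-diol | COc1cc(O)c2c(c1CC=C(C)C)O[C@H](c1ccc(O)cc1)C[C@H]2O | target

**Step count and risks**

Total steps: 9. Longest linear sequence: 8 (steps 1, 2, 3, 4, 5, 7, 8, 9); step 6 is a one-step side branch.

Steps most likely to fail: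

1. Step 7 (Proposed new method). The risks are insufficient facial discrimination by the catalyst (low enantiomeric purity at C2), acid-induced cyclisation of the free OH onto the prenyl alkene, and cationic oligomerisation of the vinylphenol. Fallback with known chemistry: it sets out from 8 and 10 and runs the same three-component cycloaddition with an achiral Lewis acid (Sc(OTf)3 cat., HC(OMe)3, CH2Cl2, 0 °C). This should give the racemic 2,4-trans ether F1, which is resolved by preparative chromatography on a chiral stationary phase (amylose tris(3,5-dimethylphenylcarbamate)). The (2S,4R) enantiomer is 13, where the route is rejoined.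

2. Step 8. The risks are poor facial selectivity in the capture of the C4 cation by water and erosion of the trans preference by reversible ionisation, with loss of H-3 to the flav-3-ene as a side path. Fallback: it sets out from 13, with the hydrolysis run without regard to C4, so that 14 forms together with the 2,4-cis alcohol F2. The mixture is oxidised with MnO2 (CH2Cl2, rt) to the (2S)-flavanone F3. Reagent-controlled CBS reduction ((S)-Me-CBS, excess BH3·SMe2 to cover the free phenol, THF, −20 °C) should then deliver the 4R alcohol, and the route is rejoined at 14.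

3. Step 1. The risks are over-methylation and methylation at an ortho oxygen or at ring carbon. Fallback: it sets out from 1, which is exhaustively O-methylated (excess Me2SO4, K2CO3, acetone, reflux) to 2,4,6-trimethoxybenzaldehyde F4. Chelation-controlled cleavage of both methyl ethers ortho to the formyl group with AlCl3 (excess, CH2Cl2, rt to reflux) should then give 2, where the route is rejoined.

Further compounds
F1 | step 7 | racemic 2,4-trans 4-[5-(tert-butyldimethylsilyloxy)-4,7-dimethoxy-8-(3-methylbut-2-en-1-yl)-3,4-dihydro-2H-chromen-2-yl]phenol (13 and its enantiomer) | COc1cc(O[Si](C)(C)C(C)(C)C)c2c(c1CC=C(C)C)O[C@H](c1ccc(O)cc1)C[C@H]2OC.COc1cc(O[Si](C)(C)C(C)(C)C)c2c(c1CC=C(C)C)O[C@@H](c1ccc(O)cc1)C[C@@H]2OC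
F2 | step 8 | (2S,4S)-5-(tert-butyldimethylsilyloxy)-2-(4-hydroxyphenyl)-7-methoxy-8-(3-methylbut-2-en-1-yl)-3,4-dihydro-2H-chromen-4-ol (2,4-cis epimer of 14) | COc1cc(O[Si](C)(C)C(C)(C)C)c2c(c1CC=C(C)C)O[C@H](c1ccc(O)cc1)C[C@@H]2O
F3 | step 8 | (2S)-5-(tert-butyldimethylsilyloxy)-2-(4-hydroxyphenyl)-7-methoxy-8-(3-methylbut-2-en-1-yl)-2,3-dihydro-4H-chromen-4-one | COc1cc(O[Si](C)(C)C(C)(C)C)c2c(c1CC=C(C)C)O[C@H](c1ccc(O)cc1)CC2=O
F4 | step 1 | 2,4,6-trimethoxybenzaldehyde | COc1cc(OC)c(C=O)c(OC)c1
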